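Follow one electrophile molecule.

electrophile 1.3 M; nucleophile 1.04 M; time 20 h

    nucleophile + acid set free ⇌ protonated nucleophile, settled at all times (K1 = 87 /M)
    free base + target → over-reaction product (k2 = 0.0296 /M/min)
    electrophile + nucleophile → acid set free + target (k3 = 0.254 /M/min)
    acid set free + free base ⇌ salt of the base, settled at all times (K4 = 49000 /M)
    electrophile + acid set free → side product (k5 = 0.00684 /M/min)

- the concentration of free base at which the part of the electrophile that has reacted at 20 h is just 90%, in M

The nucleophile, here the limiting reagent, covers 0.800 of the electrophile charge, so the missing 0.100 has to take the other fork, the step with the acid set free. How much acid can you leave open for it? The free base binds acid far more tightly than the nucleophile does, so in my reckoning each base holds one acid, and the spare acid is 0.800 minus the base fraction.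

How quickly does that spare acid work? Take the half-life of acid by the side step at full electrophile charge, 1.30 h, and divide it by the fraction of electrophile left. That fraction falls from 0.200 to 0.100, with a geometric mean of 0.141, which gives 9.19 h. The 20 h are therefore 2.18 such half-lives, and 0.221 of the spare acid stays unused. The spare acid must then be 0.128, so the base is 0.672 of the charge, or 0.873 M, with over-reaction not counted.

The forecast is higher than my figure: it gives 0.9 M, with the base “near 0.86 M, plus about 0.04 M lost to over-reaction”.

The simulation gives 0.899 M of free base. At 10.0 h, the side step has 68% of its turnover up to 20 h behind it. With 0.100 of the electrophile charge left at 20 h, the acid's half-life by the side step has stretched to 13.0 h. At 60.0 h, 94.4% of the electrophile is used, and that half-life is 23.2 h.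

All constants were set for the occasion; the run is a simulation.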